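| setting | summer | autumn | dusk | flask |
|---|---|---|---|---|
| solid substrate | 0.17 M | 0.26 M | 0.34 M | 0.34 M |
| reagent | 0.204 M (in portions, 2) | 0.204 M (in portions, 2) | 0.31 M (in portions, 2) | 0.204 M (in portions, 2) |
| remark | run made earlier; portions every 80 s | run made earlier; portions every 80 s | run made earlier; portions every 80 s | the portions of reagent follow each other after 80 s, the first at the start |
| time |  |  |  | 2.5 min |

- summer (time / min: target / %, isomer of the product / %, solid substrate / %): 0.667: 17.6, 42.1, 0; 1.33: 17.8, 42.0, 0; 2.00: 29.5, 68.7, 0; 2.50: 30.3, 69.3, 0.1; 3.00: 29.5, 69.7, 0.5
- autumn (time / min: target / %, isomer of the product / %, solid substrate / %): 0.250: 11.0, 25.7, 1.0; 0.833: 12.2, 26.9, 0.5; 1.33: 12.1, 27.4, 0.4; 2.00: 23.3, 54.0, 0; 3.00: 22.8, 54.8, 0.5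
- dusk (time / min: target / %, isomer of the product / %, solid substrate / %): 0.250: 12.3, 29.5, 4.2; 0.417: 13.2, 31.6, 0; 0.833: 13.8, 32.3, 0; 1.50: 24.1, 56.1, 0; 3.00: 27.2, 62.9, 0.3

(scatter of a reading: 0.5 percentage points)

- given per volume of solution although it is solid: solid substrate
- the analysis behind the earlier runs scatters by 0.5 percentage points, standard deviation
- at the start none of the solid substrate is in solution

- target present at 2.5 min, in percent of the solid substrate charged
- isomer of the product present at 2.5 min, in percent of the solid substrate charged

**Summer's leftover.** The summer run carried reagent at 1.20 times the solid substrate, and target plus isomer of the product reached 99.6 % of the charge, so that run ended with reagent over.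

**The share.** An even split is the zero of the scale. From the summer reading at 2.50 min and the autumn and dusk readings at 3.00 min I got 30.0 % for the target share, the part of target plus isomer of the product that is target. That is less than an even 0.5.

**My bracket.** In the flask, reagent covers 60.0 % of the charge, which makes it the limiting reagent. Multiplying by the share, I put the upper edge at 18.0 % target and 42.0 % isomer of the product. For the lower edge I used the autumn run, which stood at 98.5 % of its own reagent cover at 2.00 min, earlier than the asked 2.5 min. That gave 17.8 % and 41.4 %. Each edge carries the scatter of the readings.

**The forecast.** It gave 17.9 % target and 41.7 % isomer of the product, calling “The flask is reagent-limited”. Both numbers lie above my lower edge and below my upper one.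

**The result.** The flask gave 18.0 % target and 42.0 % isomer of the product.

    starting material + reagent → target (k = 0.370 M⁻¹ s⁻¹)
    solid substrate ⇌ starting material, rate k2*(cs2 - [starting material]) while solid is left; crystals form when [starting material] > cs2 (solubility = 0.210 M, k = 0.280 s⁻¹)
    starting material + reagent → isomer of the product (k = 0.860 M⁻¹ s⁻¹)

**One reason.** The passing of starting material and reagent into isomer of the product is the main reason the flask holds 18.0 % target. The same run without that step gives 59.5 %, and the share of that is 17.8 %. Less reagent moves the number: a flask like this one with 0.051 M of reagent has a cover of 15.0 %, the share of that is 4.51 %, and that flask holds 4.51 % target.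

(The runs come from a simulation from invented constants; noise was put on by code.)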